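## Structural features

The target is an open C12 chain (C1 carboxyl to C12 ketone) with a (2E,4E)-dienoic acid at C1–C5, a 4-aminophenyl ketone at C12 and a 1-hydroxyethyl branch (carbinol carbon C1') on C6; its only ring is the benzene ring. Five stereocentres lie between the two π-systems: C1' (S), C6 (S) and C7 (R) are contiguous, C7 and C9 (S) carry syn methyl groups across the C8 methylene, and C9 stands next to the C10 (R) carbinol, anti to its hydroxyl. C6 is a tertiary allylic branch point flanked by stereocentres, and the C7–C8–C9 unit has no heteroatom through which aldol logic could reach it. Fragile groups are the β-hydroxy aryl ketone (retro-aldol and β-elimination in base, dehydration in strong acid), the free aniline (oxidation, condensation with aldehydes) and the dienoic acid (conjugate addition, isomerisation, vinylogous acidity of C6–H). The real difficulty is the stereopentad C1'/C6/C7/C9/C10, spread over six chain carbons with only two oxygen handles. The feature exploited is that C5 can be taken to the carbonyl level and C10 bears oxygen: joining C5 to C10 in place of the C10–O bond closes a six-membered carbocycle C5–C6–C7–C8–C9–C10. In that ring the C7 and C9 methyls are cis-1,3 (the meso pattern of cis-3,5-dimethylcyclohexanone), the C10 substituent is trans to the C9 methyl and the C6 branch, once installed, is trans to the C7 methyl, so every substituent is equatorial. The route is therefore a Baeyer–Villiger cleavage of an all-equatorial 2-allyl-cis-3,5-dimethylcyclohexanone, obtained by desymmetrising the meso ketone, to a seven-membered lactone on which C6 and C1' are then set.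

## Logic of the disconnections

24 to 23: the O–tert-butyl bond of the ester, the N–CO2tBu bond and the O–Si bond are cut together. All three are acid-labile, so one final operation frees the acid, the aniline and the C1' alcohol without base near the β-hydroxy ketone. The demand is an acid exposure cold and short enough to leave the C10 carbinol intact.

23 to 22: the C12 carbonyl is taken back to a C12 carbinol. A C12 ketone makes C11 acidic and the C10 oxygen a β-leaving group, so C12 stays at the alcohol level through the hydride and olefination steps. Both C12 epimers are acceptable, which removes one stereochemical demand. The oxidant must tell the benzylic C12–OH from the aliphatic C10–OH.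

22 to 17 and 20: the C4=C5 double bond is cut. This removes the whole dienoate as a four-carbon phosphonate and leaves C5 as an aldehyde. The forward step must be E-selective and must not epimerise C6, which is α to the aldehyde. 20 is cut at its P–C bond to 18 and 19.

17 to 16: the C5 aldehyde and the C10 hydroxyl are reconnected as one ester function (C5–O–C10). Two functional groups become one seven-membered ring that protects both and fixes the conformation. The forward step must stop the hydride at the aldehyde level.

16 to 13 and 14: the C12–aryl bond is cut. The aryl group arrives as a purchased, carbamate-protected unit. The nucleophile must be non-basic (C12 aldehyde with a β-acyloxy group) and must not touch the lactone.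

13 to 11: C12 is traced back to an internal alkene carbon, so the side chain on C10 becomes an allyl group. A terminal alkene is the one C11–C12 precursor that tolerates peracid, amide bases and hydride. The cleavage must be done while no other alkene is present, hence before the diene.

11 to 10 to 9 to 7: the O–Si bond, then the C1' carbinol (back to a ketone), then the C6–C1' bond are cut. In 7 the lactone α-methylene C6 is the only acidic site. In 9, C6 is configurationally labile and should settle trans to the C7 methyl; C1' then follows from C6 by chelation. Two stereocentres are removed without any new chiral reagent. The demands are the C6 equilibrium and the facial selectivity of the chelate.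

7 to 5 (key): the C10–O bond is replaced by a C10–C5 bond. The acyclic triad C7/C9/C10 becomes an all-equatorial trisubstituted cyclohexanone in which C10 is α to the carbonyl and thermodynamically controlled. The forward step must migrate C10 (not C6) with retention and spare the alkene.

5 to 3 to 1: the C10–C11 bond is cut, then the enol silane is taken back to the meso ketone. 1 already contains C5–C10 and both methyl groups in the right relative configuration. The only absolute stereochemical event is the choice between two enantiotopic α-protons; the allylation must go trans to the C9 methyl, which is also the thermodynamic outcome.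

## Other disconnections considered

Alternative 1: Cut C10–C11 (aldol) and C4=C5 (olefination), the route most chemists would draw first. The forward key step is a boron-mediated aldol of an N-protected 4-aminophenyl methyl ketone with aldehyde A1 to give adduct A2. C10 must be set anti to the C9 methyl, against the intrinsic 1,2-induction of an α-methyl aldehyde (anti-Felkin sense), with a methyl ketone enolate that discriminates weakly. Each of the five stereocentres in A1 would be bought separately with an auxiliary or chiral reagent, and the syn-1,3-dimethyl unit needs an sp3–sp3 junction at C8. Nothing is relayed, and the route would be markedly longer.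

Alternative 2: Cut C6–C7 by an Ireland–Claisen rearrangement of the lactate-derived allylic propanoate A3 to acid A4. One chair transition state would set C6, C7 and the (E)-C4=C5 alkene. C8 then emerges as a carboxyl that must be reduced and joined to C9 by alkylation, and C9 and C10 still need their own asymmetric steps. The allylic carbinol of A3 needs an asymmetric step of its own. The outcome also depends on the ketene acetal geometry and on the bias of the C1' silyloxy centre at the allyl terminus. Only two of five centres come from the key event.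

Alternative 3: Cut the same C5–C10 ring bond by ozonolysis rather than oxygen insertion. An isopropenyl cuprate would add to enone A5, the enolate would be trapped as enol silane A6, and ozonolysis would give keto aldehyde acid A7. The ring relays only C6. C10 emerges as a carboxyl, so its carbinol would have to be made later by the acyclic aldol of Alternative 1. C1' would need a reagent-controlled reduction next to C6, which in A7 sits between two carbonyls and is configurationally labile. A5 is also not an article of commerce in enantiopure form. The Baeyer–Villiger cut keeps oxygen on C10 with retention and leaves C6 as a lactone α-methylene, so all centres are relayed.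

Key step: step 3

Assumption: the (S,S) amide base is taken to remove the axial α-proton that leads to the (3S,5R) enol silane, by analogy with 4-substituted cyclohexanones; should the sense be opposite, the equally available (R,R) amine is used.

## Route

Step 1
Reactants: 1 cis-3,5-dimethylcyclohexan-1-one
Product: 3 trimethyl{[(3S,5R)-3,5-dimethylcyclohex-1-en-1-yl]oxy}silane, via lithium enolate 2 (not isolated)
Conditions: (S,S)-bis(1-phenylethyl)amine, n-BuLi, LiCl, THF, −78 °C; then TMSCl and 1, −100 °C
Reagents that add atoms: chlorotrimethylsilane, C[Si](C)(C)Cl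
Why: Enantioselective deprotonation of a meso ketone by a C2-symmetric chiral lithium amide, with silyl trapping of the enolate. No stereocentre is created, but the choice between the two enantiotopic axial α-protons makes the two methyl-bearing carbons non-equivalent and fixes the absolute configuration of the whole series.

Step 2
Reactants: 3 trimethyl{[(3S,5R)-3,5-dimethylcyclohex-1-en-1-yl]oxy}silane
Product: 5 (2R,3S,5R)-3,5-dimethyl-2-(prop-2-en-1-yl)cyclohexan-1-one, via benzyltrimethylammonium enolate 4 (not isolated)
Conditions: anhydrous BnMe3N+ F−, 4 Å molecular sieves, allyl bromide (3 equiv), THF, 0 °C to rt; work-up; then K2CO3, MeOH, rt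
Reagents that add atoms: allyl bromide, C=CCBr
Why: Fluoride-induced cleavage of the enol silane gives the quaternary ammonium enolate 4 regiospecifically, and because the halide is present from the start, C-allylation should outrun proton exchange with the product, which would pass through the meso ketone and erode the enantiomeric purity. The allyl group should enter anti to the neighbouring C3 methyl; because C2 is α to the ketone and the 2,3-trans-3,5-cis isomer is all-equatorial, the base treatment corrects any cis isomer.

Step 3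
Reactants: 5 (2R,3S,5R)-3,5-dimethyl-2-(prop-2-en-1-yl)cyclohexan-1-one
Product: 7 (4R,6S,7R)-4,6-dimethyl-7-(prop-2-en-1-yl)oxepan-2-one, via Criegee adduct 6 (not isolated)
Conditions: mCPBA (1.2 equiv), NaHCO3, CH2Cl2, 0 °C to rt
Reagents that add atoms: 3-chloroperoxybenzoic acid, O=C(OO)c1cccc(Cl)c1
Why: Baeyer–Villiger oxidation: the peracid adds to the ketone to give Criegee adduct 6, and the ring carbon best able to carry positive charge migrates to oxygen, antiperiplanar to the breaking O–O bond, as 3-chlorobenzoate leaves. The closest known reaction type is the oxidation of 2-alkylcyclohexanones to 7-alkyloxepan-2-ones. The seven-membered lactone arises by ring expansion (1,2-shift of ring carbon C2 with insertion of oxygen into the C1–C2 bond), not by cyclisation, so no ring-closure mode has to be met. No stereocentre is created: the migrating carbon keeps its configuration, so the (2R) centre of 5 becomes the (7R) C–O centre (C10 of the target), and the two methyl-bearing carbons are untouched. Regioselectivity between the secondary, allyl-bearing ring carbon C2 and the primary ring carbon C6 is secured by the higher migratory aptitude of the secondary carbon. Chemoselectivity between ketone and terminal alkene rests on the low nucleophilicity of a monosubstituted alkene, the buffer, the small excess of peracid and the low temperature. In one operation the ring-held array becomes an acyclic one with oxygen on C10, a carboxyl at C5 and an enolisable methylene at C6.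

Step 4
Reactants: 7 (4R,6S,7R)-4,6-dimethyl-7-(prop-2-en-1-yl)oxepan-2-one
Product: 9 (3R,4R,6S,7R)-3-acetyl-4,6-dimethyl-7-(prop-2-en-1-yl)oxepan-2-one, via lactone lithium enolate 8 (not isolated)
Conditions: LiN(i-Pr)2 (2.2 equiv), THF, −78 °C; MeC(O)N(OMe)Me, −78 to −30 °C; aq. NH4Cl
Reagents that add atoms: N-methoxy-N-methylacetamide, CC(=O)N(C)OC
Why: Crossed Claisen acylation of a lactone enolate with an N-methoxy-N-methylamide, which stops at the ketone stage; the second equivalent of base holds the product as its enolate until the quench. C3 of 9 lies between two carbonyls and is labile, so it should settle trans to the C4 methyl, the arrangement with all four ring substituents equatorial.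

Step 5
Reactants: 9 (3R,4R,6S,7R)-3-acetyl-4,6-dimethyl-7-(prop-2-en-1-yl)oxepan-2-one
Product: 10 (3R,4R,6S,7R)-3-[(1S)-1-hydroxyethyl]-4,6-dimethyl-7-(prop-2-en-1-yl)oxepan-2-one
Conditions: Zn(BH4)2, Et2O, −20 to 0 °C
Reagents that add atoms: none
Why: Chelation-controlled reduction of an α-substituted β-keto ester: zinc bridges the lactone and ketone carbonyls, and hydride attacks the ketone from the face of the small C3–H, anti to the C3–C4 ring bond. This is the known syn-selective reduction and gives the (1S) carbinol from the (3R) centre; the lactone and the alkene are not reduced.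

Step 6
Reactants: 10 (3R,4R,6S,7R)-3-[(1S)-1-hydroxyethyl]-4,6-dimethyl-7-(prop-2-en-1-yl)oxepan-2-one
Product: 11 (3R,4R,6S,7R)-3-[(1S)-1-(tert-butyldimethylsilyloxy)ethyl]-4,6-dimethyl-7-(prop-2-en-1-yl)oxepan-2-one
Conditions: TBSOTf, 2,6-lutidine, CH2Cl2, −78 °C
Reagents that add atoms: tert-butyldimethylsilyl trifluoromethanesulfonate, CC(C)(C)[Si](C)(C)OS(=O)(=O)C(F)(F)F
Why: Standard silylation of a secondary alcohol under non-nucleophilic base at low temperature, which avoids β-elimination of the β-hydroxy lactone. The silyl ether later prevents retro-aldol and elimination at the C5 aldehyde stage.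

Step 7
Reactants: 11 (3R,4R,6S,7R)-3-[(1S)-1-(tert-butyldimethylsilyloxy)ethyl]-4,6-dimethyl-7-(prop-2-en-1-yl)oxepan-2-one
Product: 13 2-[(2R,3S,5R,6R)-6-[(1S)-1-(tert-butyldimethylsilyloxy)ethyl]-3,5-dimethyl-7-oxooxepan-2-yl]acetaldehyde, via ozonide 12 (not isolated)
Conditions: O3, CH2Cl2, −78 °C; PPh3, −78 °C to rt
Reagents that add atoms: ozone, [O-][O+]=O
Why: Ozonolysis of the only alkene in the molecule with reductive work-up; lactone and silyl ether are inert. The β-acyloxy aldehyde is used crude to avoid base- or silica-induced elimination.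

Step 8
Reactants: 13 2-[(2R,3S,5R,6R)-6-[(1S)-1-(tert-butyldimethylsilyloxy)ethyl]-3,5-dimethyl-7-oxooxepan-2-yl]acetaldehyde; 14 tert-butyl (4-iodophenyl)carbamate
Product: 16 tert-butyl {4-[2-[(2R,3S,5R,6R)-6-[(1S)-1-(tert-butyldimethylsilyloxy)ethyl]-3,5-dimethyl-7-oxooxepan-2-yl]-1-hydroxyethyl]phenyl}carbamate (both carbinol epimers), via arylchromium dichloride 15 (not isolated)
Conditions: CrCl2 (4 equiv), NiCl2 (2 mol %), DMF, rt
Reagents that add atoms: none
Why: Nozaki–Hiyama–Kishi arylation: zerovalent nickel inserts into the C–I bond, the aryl group passes to trivalent chromium, and 15 adds to the aldehyde only. The reagent is non-basic, so the lactone, the N–H and the β-acyloxy aldehyde are tolerated; the new C12 carbinol is left as a mixture because it is oxidised in step 12.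

Step 9
Reactants: 16 tert-butyl {4-[2-[(2R,3S,5R,6R)-6-[(1S)-1-(tert-butyldimethylsilyloxy)ethyl]-3,5-dimethyl-7-oxooxepan-2-yl]-1-hydroxyethyl]phenyl}carbamate
Product: 17 tert-butyl {4-[(3R,4S,6R,7R,8S)-8-(tert-butyldimethylsilyloxy)-7-formyl-1,3-dihydroxy-4,6-dimethylnonyl]phenyl}carbamate (both C1 epimers; written as the open hydroxy aldehyde)
Conditions: i-Bu2AlH (4 equiv), CH2Cl2, −78 °C; aq. potassium sodium tartrate
Reagents that add atoms: none
Why: Partial reduction of a lactone: hydride adds once at −78 °C and the aldehyde is released only on work-up, which also frees the C10 hydroxyl. The extra equivalents are consumed by the O–H and N–H protons; carbamate and silyl ether are untouched.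

Step 10
Reactants: 18 tert-butyl (E)-4-bromobut-2-enoate; 19 triethyl phosphite
Product: 20 tert-butyl (E)-4-(diethoxyphosphoryl)but-2-enoate
Conditions: neat, 120 °C
Reagents that add atoms: none
Why: Michaelis–Arbuzov reaction of a primary allylic bromide; SN2 attack of phosphorus and dealkylation by bromide, with the conjugated E-alkene retained.

Step 11
Reactants: 17 tert-butyl {4-[(3R,4S,6R,7R,8S)-8-(tert-butyldimethylsilyloxy)-7-formyl-1,3-dihydroxy-4,6-dimethylnonyl]phenyl}carbamate; 20 tert-butyl (E)-4-(diethoxyphosphoryl)but-2-enoate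
Product: 22 tert-butyl (2E,4E,6S,7R,9S,10R)-12-[4-(tert-butoxycarbonylamino)phenyl]-6-[(1S)-1-(tert-butyldimethylsilyloxy)ethyl]-10,12-dihydroxy-7,9-dimethyldodeca-2,4-dienoate (both C12 epimers), via lithiated phosphonate 21 (not isolated)
Conditions: LiN(SiMe3)2, 20 (excess), THF, −78 °C; then 17, −78 to 0 °C
Reagents that add atoms: none
Why: Vinylogous Horner–Wadsworth–Emmons olefination, which should give the new C4=C5 bond with E geometry while the existing alkene stays E. The stabilised anion 21 is too weak a base to deprotonate the free hydroxyls, and olefination should outrun epimerisation at C6.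

Step 12
Reactants: 22 tert-butyl (2E,4E,6S,7R,9S,10R)-12-[4-(tert-butoxycarbonylamino)phenyl]-6-[(1S)-1-(tert-butyldimethylsilyloxy)ethyl]-10,12-dihydroxy-7,9-dimethyldodeca-2,4-dienoate
Product: 23 tert-butyl (2E,4E,6S,7R,9S,10R)-12-[4-(tert-butoxycarbonylamino)phenyl]-6-[(1S)-1-(tert-butyldimethylsilyloxy)ethyl]-10-hydroxy-7,9-dimethyl-12-oxododeca-2,4-dienoate
Conditions: MnO2 (activated, excess), CH2Cl2, rt
Reagents that add atoms: none
Why: Chemoselective oxidation of a benzylic alcohol by MnO2; the aliphatic C10 carbinol, the dienoate and the carbamate are not oxidised under these neutral conditions. Both C12 epimers converge on one ketone.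

Step 13
Reactants: 23 tert-butyl (2E,4E,6S,7R,9S,10R)-12-[4-(tert-butoxycarbonylamino)phenyl]-6-[(1S)-1-(tert-butyldimethylsilyloxy)ethyl]-10-hydroxy-7,9-dimethyl-12-oxododeca-2,4-dienoate
Product: 24 (2E,4E,6S,7R,9S,10R)-12-(4-aminophenyl)-10-hydroxy-6-[(1S)-1-hydroxyethyl]-7,9-dimethyl-12-oxododeca-2,4-dienoic acid
Conditions: TFA/CH2Cl2/H2O (10:10:1), 0 °C to rt; pH 6 buffer work-up
Reagents that add atoms: none
Why: Acidolysis removes the tert-butyl ester, the tert-butyl carbamate and the secondary silyl ether in one operation. No base is used, so the β-hydroxy ketone is not exposed to retro-aldol conditions, and no stereocentre is touched.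

## Compound list

1 | cis-3,5-dimethylcyclohexan-1-one (meso) | O=C1C[C@H](C)C[C@H](C)C1 | starting material
2 | lithium (3S,5R)-3,5-dimethylcyclohex-1-en-1-olate | [Li]OC1=C[C@@H](C)C[C@@H](C)C1 | intermediate (not isolated)
3 | trimethyl{[(3S,5R)-3,5-dimethylcyclohex-1-en-1-yl]oxy}silane | C[Si](C)(C)OC1=C[C@@H](C)C[C@@H](C)C1 | intermediate
4 | benzyltrimethylammonium (3S,5R)-3,5-dimethylcyclohex-1-en-1-olate | C[N+](C)(C)Cc1ccccc1.[O-]C1=C[C@@H](C)C[C@@H](C)C1 | intermediate (not isolated)
5 | (2R,3S,5R)-3,5-dimethyl-2-(prop-2-en-1-yl)cyclohexan-1-one | O=C1C[C@H](C)C[C@H](C)[C@H]1CC=C | intermediate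
6 | Criegee adduct: (2R,3S,5R)-1-hydroxy-3,5-dimethyl-2-(prop-2-en-1-yl)cyclohexyl 3-chloroperoxybenzoate | OC1(OOC(=O)c2cccc(Cl)c2)C[C@H](C)C[C@H](C)[C@H]1CC=C | intermediate (not isolated)
7 | (4R,6S,7R)-4,6-dimethyl-7-(prop-2-en-1-yl)oxepan-2-one | O=C1C[C@H](C)C[C@H](C)[C@@H](CC=C)O1 | intermediate
8 | lithium enolate of 7: lithium (4R,6S,7R)-4,6-dimethyl-7-(prop-2-en-1-yl)-4,5,6,7-tetrahydrooxepin-2-olate | [Li]OC1=C[C@H](C)C[C@H](C)[C@@H](CC=C)O1 | intermediate (not isolated)
9 | (3R,4R,6S,7R)-3-acetyl-4,6-dimethyl-7-(prop-2-en-1-yl)oxepan-2-one | O=C1[C@@H](C(C)=O)[C@H](C)C[C@H](C)[C@@H](CC=C)O1 | intermediate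
10 | (3R,4R,6S,7R)-3-[(1S)-1-hydroxyethyl]-4,6-dimethyl-7-(prop-2-en-1-yl)oxepan-2-one | O=C1[C@@H]([C@H](C)O)[C@H](C)C[C@H](C)[C@@H](CC=C)O1 | intermediate
11 | (3R,4R,6S,7R)-3-[(1S)-1-(tert-butyldimethylsilyloxy)ethyl]-4,6-dimethyl-7-(prop-2-en-1-yl)oxepan-2-one | O=C1[C@@H]([C@H](C)O[Si](C)(C)C(C)(C)C)[C@H](C)C[C@H](C)[C@@H](CC=C)O1 | intermediate
12 | ozonide of 11 (1,2,4-trioxolan-3-ylmethyl group on the lactone C7) | O=C1[C@@H]([C@H](C)O[Si](C)(C)C(C)(C)C)[C@H](C)C[C@H](C)[C@@H](CC2OCOO2)O1 | intermediate (not isolated)
13 | 2-[(2R,3S,5R,6R)-6-[(1S)-1-(tert-butyldimethylsilyloxy)ethyl]-3,5-dimethyl-7-oxooxepan-2-yl]acetaldehyde | O=C1[C@@H]([C@H](C)O[Si](C)(C)C(C)(C)C)[C@H](C)C[C@H](C)[C@@H](CC=O)O1 | intermediate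
14 | tert-butyl (4-iodophenyl)carbamate | CC(C)(C)OC(=O)Nc1ccc(I)cc1 | starting material
15 | [4-(tert-butoxycarbonylamino)phenyl]chromium dichloride (trivalent chromium) | CC(C)(C)OC(=O)Nc1ccc([Cr](Cl)Cl)cc1 | intermediate (not isolated)
16 | tert-butyl {4-[2-[(2R,3S,5R,6R)-6-[(1S)-1-(tert-butyldimethylsilyloxy)ethyl]-3,5-dimethyl-7-oxooxepan-2-yl]-1-hydroxyethyl]phenyl}carbamate (both carbinol epimers) | O=C1[C@@H]([C@H](C)O[Si](C)(C)C(C)(C)C)[C@H](C)C[C@H](C)[C@@H](CC(O)c2ccc(NC(=O)OC(C)(C)C)cc2)O1 | intermediate
17 | tert-butyl {4-[(3R,4S,6R,7R,8S)-8-(tert-butyldimethylsilyloxy)-7-formyl-1,3-dihydroxy-4,6-dimethylnonyl]phenyl}carbamate (both C1 epimers) | C[C@H](O[Si](C)(C)C(C)(C)C)[C@H](C=O)[C@H](C)C[C@H](C)[C@H](O)CC(O)c1ccc(NC(=O)OC(C)(C)C)cc1 | intermediate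
18 | tert-butyl (E)-4-bromobut-2-enoate | CC(C)(C)OC(=O)/C=C/CBr | starting material
19 | triethyl phosphite | CCOP(OCC)OCC | starting material
20 | tert-butyl (E)-4-(diethoxyphosphoryl)but-2-enoate | CCOP(=O)(OCC)C/C=C/C(=O)OC(C)(C)C | intermediate
21 | lithiated 20 (lithium salt of the C4 carbanion) | [Li+].CCOP(=O)(OCC)[CH-]/C=C/C(=O)OC(C)(C)C | intermediate (not isolated)
22 | tert-butyl (2E,4E,6S,7R,9S,10R)-12-[4-(tert-butoxycarbonylamino)phenyl]-6-[(1S)-1-(tert-butyldimethylsilyloxy)ethyl]-10,12-dihydroxy-7,9-dimethyldodeca-2,4-dienoate (both C12 epimers) | C[C@H](O[Si](C)(C)C(C)(C)C)[C@H](/C=C/C=C/C(=O)OC(C)(C)C)[C@H](C)C[C@H](C)[C@H](O)CC(O)c1ccc(NC(=O)OC(C)(C)C)cc1 | intermediate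
23 | tert-butyl (2E,4E,6S,7R,9S,10R)-12-[4-(tert-butoxycarbonylamino)phenyl]-6-[(1S)-1-(tert-butyldimethylsilyloxy)ethyl]-10-hydroxy-7,9-dimethyl-12-oxododeca-2,4-dienoate | C[C@H](O[Si](C)(C)C(C)(C)C)[C@H](/C=C/C=C/C(=O)OC(C)(C)C)[C@H](C)C[C@H](C)[C@H](O)CC(=O)c1ccc(NC(=O)OC(C)(C)C)cc1 | intermediate
24 | (2E,4E,6S,7R,9S,10R)-12-(4-aminophenyl)-10-hydroxy-6-[(1S)-1-hydroxyethyl]-7,9-dimethyl-12-oxododeca-2,4-dienoic acid | C[C@H](O)[C@H](/C=C/C=C/C(=O)O)[C@H](C)C[C@H](C)[C@H](O)CC(=O)c1ccc(N)cc1 | target

## Step count and least certain steps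

Total step count: 13. Longest linear sequence: 12 steps (steps 1 to 9 and 11 to 13, from 1 to 24); step 10 is a one-step side branch.

Step 3 (key step). The peracid may epoxidise the terminal alkene in competition with the ketone oxidation; a regiochemical leak through migration of the primary ring methylene is less likely. Fallback: the alkene is removed before the oxidation. From 5, ozonolysis in CH2Cl2/MeOH with Me2S and acidic acetalisation (TsOH, HC(OMe)3) would give (2R,3S,5R)-2-(2,2-dimethoxyethyl)-3,5-dimethylcyclohexan-1-one F1. Its Baeyer–Villiger oxidation, now without any alkene, would give (4R,6S,7R)-7-(2,2-dimethoxyethyl)-4,6-dimethyloxepan-2-one F2. The acylation, zinc borohydride reduction and silylation of steps 4 to 6 would then lead through (3R,4R,6S,7R)-3-acetyl-7-(2,2-dimethoxyethyl)-4,6-dimethyloxepan-2-one F3 and (3R,4R,6S,7R)-7-(2,2-dimethoxyethyl)-3-[(1S)-1-hydroxyethyl]-4,6-dimethyloxepan-2-one F4 to (3R,4R,6S,7R)-3-[(1S)-1-(tert-butyldimethylsilyloxy)ethyl]-7-(2,2-dimethoxyethyl)-4,6-dimethyloxepan-2-one F5. Mild acetal hydrolysis (LiBF4, wet MeCN) returns to the route at 13.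

Step 1. Proton selection by the chiral base may be incomplete or may have the opposite sense, which would lower the enantiomeric purity of everything downstream. Fallback: a racemic entry with resolution. From 1, LiN(i-Pr)2 and allyl bromide (then K2CO3, MeOH) would give the racemate, an equal mixture of 5 and (2S,3R,5S)-3,5-dimethyl-2-(prop-2-en-1-yl)cyclohexan-1-one F6. Preparative chromatography on a chiral stationary phase would separate the two, and the route is rejoined at 5.

Step 4 (with step 5). The labile C3 centre of 9 may equilibrate incompletely, or its two epimers may be reduced at different rates, so that the wrong C6 configuration leaks into 10. Fallback: a kinetic aldol in place of acylation and reduction. From 7, enolisation with LiN(i-Pr)2, transmetalation with Cp2ZrCl2 and addition of acetaldehyde would form the C6–C1' bond directly. Zirconium enolates are known to give syn aldols from either enolate geometry, and attack should occur anti to the C4 methyl. This rejoins the route at 10 and makes no new compound (F0).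

Step 8. Oxidative addition and transfer of the electron-rich aryl group may be slow, and during a long reaction the aldehyde may lose the lactone carboxylate by β-elimination. Fallback: acyl cross-coupling followed by reduction. From 13, NaClO2/NaH2PO4 oxidation would give 2-[(2R,3S,5R,6R)-6-[(1S)-1-(tert-butyldimethylsilyloxy)ethyl]-3,5-dimethyl-7-oxooxepan-2-yl]acetic acid F7. EtSH with a carbodiimide would give the S-ethyl thioester of that acid F8. Liebeskind–Srogl coupling with commercial 4-(tert-butoxycarbonylamino)phenylboronic acid (Pd2(dba)3, tri(2-furyl)phosphine, monovalent copper thiophene-2-carboxylate CuO2C–C4H3S, THF, 50 °C) would give tert-butyl {4-[2-[(2R,3S,5R,6R)-6-[(1S)-1-(tert-butyldimethylsilyloxy)ethyl]-3,5-dimethyl-7-oxooxepan-2-yl]acetyl]phenyl}carbamate F9. NaBH4/CeCl3·7H2O at −40 °C reduces the aryl ketone and rejoins the route at 16.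

Step 13. The long acid exposure needed for the tert-butyl ester may dehydrate the β-hydroxy ketone or trigger retro-aldol cleavage. Fallback: the ester is cleaved by base before the ketone exists. From 17, olefination with commercial triethyl 4-phosphonocrotonate (LiN(SiMe3)2, THF) would give ethyl (2E,4E,6S,7R,9S,10R)-12-[4-(tert-butoxycarbonylamino)phenyl]-6-[(1S)-1-(tert-butyldimethylsilyloxy)ethyl]-10,12-dihydroxy-7,9-dimethyldodeca-2,4-dienoate F10. LiOH in THF/MeOH/H2O would give the corresponding dienoic acid F11. DDQ in wet CH2Cl2 would oxidise the benzylic alcohol to (2E,4E,6S,7R,9S,10R)-12-[4-(tert-butoxycarbonylamino)phenyl]-6-[(1S)-1-(tert-butyldimethylsilyloxy)ethyl]-10-hydroxy-7,9-dimethyl-12-oxododeca-2,4-dienoic acid F12. A brief treatment with TFA/H2O at 0 °C, which now has only the carbamate and the silyl ether to remove, leads to 24.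

## Further compounds

F1 | step 3 | (2R,3S,5R)-2-(2,2-dimethoxyethyl)-3,5-dimethylcyclohexan-1-one | O=C1C[C@H](C)C[C@H](C)[C@H]1CC(OC)OC
F2 | step 3 | (4R,6S,7R)-7-(2,2-dimethoxyethyl)-4,6-dimethyloxepan-2-one | O=C1C[C@H](C)C[C@H](C)[C@@H](CC(OC)OC)O1
F3 | step 3 | (3R,4R,6S,7R)-3-acetyl-7-(2,2-dimethoxyethyl)-4,6-dimethyloxepan-2-one | O=C1[C@@H](C(C)=O)[C@H](C)C[C@H](C)[C@@H](CC(OC)OC)O1
F4 | step 3 | (3R,4R,6S,7R)-7-(2,2-dimethoxyethyl)-3-[(1S)-1-hydroxyethyl]-4,6-dimethyloxepan-2-one | O=C1[C@@H]([C@H](C)O)[C@H](C)C[C@H](C)[C@@H](CC(OC)OC)O1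
F5 | step 3 | (3R,4R,6S,7R)-3-[(1S)-1-(tert-butyldimethylsilyloxy)ethyl]-7-(2,2-dimethoxyethyl)-4,6-dimethyloxepan-2-one | O=C1[C@@H]([C@H](C)O[Si](C)(C)C(C)(C)C)[C@H](C)C[C@H](C)[C@@H](CC(OC)OC)O1
F6 | step 1 | (2S,3R,5S)-3,5-dimethyl-2-(prop-2-en-1-yl)cyclohexan-1-one | O=C1C[C@@H](C)C[C@@H](C)[C@@H]1CC=C
F0 | step 4 | none | none
F7 | step 8 | 2-[(2R,3S,5R,6R)-6-[(1S)-1-(tert-butyldimethylsilyloxy)ethyl]-3,5-dimethyl-7-oxooxepan-2-yl]acetic acid | O=C1[C@@H]([C@H](C)O[Si](C)(C)C(C)(C)C)[C@H](C)C[C@H](C)[C@@H](CC(=O)O)O1
F8 | step 8 | S-ethyl 2-[(2R,3S,5R,6R)-6-[(1S)-1-(tert-butyldimethylsilyloxy)ethyl]-3,5-dimethyl-7-oxooxepan-2-yl]ethanethioate | O=C1[C@@H]([C@H](C)O[Si](C)(C)C(C)(C)C)[C@H](C)C[C@H](C)[C@@H](CC(=O)SCC)O1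
F9 | step 8 | tert-butyl {4-[2-[(2R,3S,5R,6R)-6-[(1S)-1-(tert-butyldimethylsilyloxy)ethyl]-3,5-dimethyl-7-oxooxepan-2-yl]acetyl]phenyl}carbamate | O=C1[C@@H]([C@H](C)O[Si](C)(C)C(C)(C)C)[C@H](C)C[C@H](C)[C@@H](CC(=O)c2ccc(NC(=O)OC(C)(C)C)cc2)O1
F10 | step 13 | ethyl (2E,4E,6S,7R,9S,10R)-12-[4-(tert-butoxycarbonylamino)phenyl]-6-[(1S)-1-(tert-butyldimethylsilyloxy)ethyl]-10,12-dihydroxy-7,9-dimethyldodeca-2,4-dienoate (both C12 epimers) | C[C@H](O[Si](C)(C)C(C)(C)C)[C@H](/C=C/C=C/C(=O)OCC)[C@H](C)C[C@H](C)[C@H](O)CC(O)c1ccc(NC(=O)OC(C)(C)C)cc1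
F11 | step 13 | (2E,4E,6S,7R,9S,10R)-12-[4-(tert-butoxycarbonylamino)phenyl]-6-[(1S)-1-(tert-butyldimethylsilyloxy)ethyl]-10,12-dihydroxy-7,9-dimethyldodeca-2,4-dienoic acid (both C12 epimers) | C[C@H](O[Si](C)(C)C(C)(C)C)[C@H](/C=C/C=C/C(=O)O)[C@H](C)C[C@H](C)[C@H](O)CC(O)c1ccc(NC(=O)OC(C)(C)C)cc1
F12 | step 13 | (2E,4E,6S,7R,9S,10R)-12-[4-(tert-butoxycarbonylamino)phenyl]-6-[(1S)-1-(tert-butyldimethylsilyloxy)ethyl]-10-hydroxy-7,9-dimethyl-12-oxododeca-2,4-dienoic acid | C[C@H](O[Si](C)(C)C(C)(C)C)[C@H](/C=C/C=C/C(=O)O)[C@H](C)C[C@H](C)[C@H](O)CC(=O)c1ccc(NC(=O)OC(C)(C)C)cc1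
A1 | alternative 1 | (2S,4R,5R)-5-[(1S)-1-(tert-butyldimethylsilyloxy)ethyl]-2,4-dimethylhept-6-enal | C[C@H](O[Si](C)(C)C(C)(C)C)[C@H](C=C)[C@H](C)C[C@H](C)C=O
A2 | alternative 1 | tert-butyl {4-[(3R,4S,6R,7R)-7-[(1S)-1-(tert-butyldimethylsilyloxy)ethyl]-3-hydroxy-4,6-dimethylnon-8-enoyl]phenyl}carbamate | C[C@H](O[Si](C)(C)C(C)(C)C)[C@H](C=C)[C@H](C)C[C@H](C)[C@H](O)CC(=O)c1ccc(NC(=O)OC(C)(C)C)cc1
A3 | alternative 2 | (2R,3E,5S)-5-(tert-butyldimethylsilyloxy)-1-[(4-methoxybenzyl)oxy]hex-3-en-2-yl propanoate | CCC(=O)O[C@@H](COCc1ccc(OC)cc1)/C=C/[C@H](C)O[Si](C)(C)C(C)(C)C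
A4 | alternative 2 | (2S,3R,4E)-3-[(1S)-1-(tert-butyldimethylsilyloxy)ethyl]-6-[(4-methoxybenzyl)oxy]-2-methylhex-4-enoic acid | C[C@H](O[Si](C)(C)C(C)(C)C)[C@H](/C=C/COCc1ccc(OC)cc1)[C@H](C)C(=O)O
A5 | alternative 3 | (4R,6S)-4,6-dimethylcyclohex-2-en-1-one | O=C1C=C[C@H](C)C[C@@H]1C
A6 | alternative 3 | trimethyl{[(3S,4R,6S)-4,6-dimethyl-3-(prop-1-en-2-yl)cyclohex-1-en-1-yl]oxy}silane | C[Si](C)(C)OC1=C[C@@H](C(C)=C)[C@H](C)C[C@@H]1C
A7 | alternative 3 | (2S,4R,5S)-5-acetyl-2,4-dimethyl-6-oxohexanoic acid | CC(=O)[C@H](C=O)[C@H](C)C[C@H](C)C(=O)O
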